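The pitfall is to treat the coupling partner as a charge to be set against the substrate: none of it is dissolved at the start, and what the flask later contains has crossed over from the gas.

    substrate + coupling partner → target (k1 = 4.8 M⁻¹ s⁻¹)
    substrate + 2 coupling partner → side product (k2 = 4500 M⁻² s⁻¹)
    2 substrate → homo dimer (k3 = 2.1 × 10⁻⁴ M⁻¹ s⁻¹)
    gas ⇌ coupling partner, rate k4*(csat - [coupling partner]) (k4 = 2.6 s⁻¹, csat = 1.1 mM)

| flask | substrate | gas | time |
|---|---|---|---|
| Tuesday's | 0.0025 M | 1.1 mM (held) | 5.0 min |
| Thursday's | 0.0050 M | 1.1 mM (held) | 5.0 min |
| Saturday's | 0.010 M | 1.1 mM (held) | 5.0 min |
| Sunday's | 0.020 M | 1.1 mM (held) | 5.0 min |

- in percentages every species weighs as the substrate in it: one homo dimer counts as two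
- two of one species on the left: rate k times its square, two consumed each time
- at the start none of coupling partner is dissolved
- "hardly changes" means that all values lie within two and a half points (for a concentration: within two and a half percent of the largest)
- run time (Tuesday's): 5.0 min

- amount of target at the end, in percent of the substrate charged for Tuesday's, Thursday's, Saturday's, Sunday's, in this order
- the course of these numbers from the first flask to the last (falls, then rises / rises all the way / falls all the way / hardly changes / rises, then falls)

**Filling first.** The solution fills with a time of 0.385 s, and because that is far shorter than the run of 5.0 min, you may start the reckoning with the coupling partner at its saturation level, 1.1 mM.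

**Target share.** At that level both couplings are pseudo-first-order in substrate, and step 1 takes 49.2% of the substrate consumed. This target share is step 1's rate over the sum of the two coupling rates, so it depends on the dissolved partner and not on the substrate charge. Even in Sunday's flask, the homo dimer step removes substrate at 5.04 × 10⁻⁴ min⁻¹ at the start, far slower than the 0.644 min⁻¹ of the couplings, so you can drop it.

**Closed form.** The substrate fraction then decays as a plain exponential, and 4.01% of the charge remains at the end. Target is the share times the fraction consumed, 47.3%, the same for every charge.

**Weak link.** The level cannot be exactly saturation, because transfer needs a gap to match the demand, with step 1 taking one partner and step 2 taking two. Set transfer equal to demand: the relative gap starts at 11.3% in Sunday's flask and 1.41% in Tuesday's. It shrinks with the substrate left, so averaged over the substrate consumed it is 5.65% for Sunday's, half of its starting value. That puts Sunday's partner near 1.04 mM, which raises the share to 50.7% but leaves 5.24% of the substrate unconsumed. Sunday's target is then 48.0%, a rise of 0.70 percentage points over the flat figure. The gap scales with the charge, so Thursday's and Saturday's fall between, and you commit to a row that hardly changes.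

**The forecast.** It gives 47.3%, 47.4%, 47.7% and 48.1%, a course that hardly changes, noting that “Higher loading lowers the partner level only slightly”.

**The flasks.** The row comes out at 47.4%, 47.6%, 47.8% and 48.2%: it hardly changes, and Sunday's flask gives more than Tuesday's. Tuesday's flask still holds 4.11% of its substrate at 5.00 min, against the 4.01% reckoned. The target share of 49.2% is where Tuesday's target should end, and at 50.0 min, with substrate at 0%, it stands at 49.5%. Sunday's raised share is 50.7%, and at 50.0 min, with substrate at 0%, Sunday's target stands at 50.6%.

The constants used here were chosen freely; the run is a simulation.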